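**Retrosynthetic overview** (C1′–C4′ = the butyl chain of the target)

1. Key disconnection, C2′–C3′: two molecules of aryl ethyl ketone 1, as lithium enolate 2 and then chiral titanium bis-enolate 3, are joined α-carbon to α-carbon by one-electron oxidation (one enolate becomes an enolonium-type electrophile), giving the C2-symmetric (2R,3R)-1,4-diketone 4 with both methyl stereocentres set.
2. Both C=O groups and both O-benzyl groups of 4 are removed by hydrogenolysis (through tetraol 5), giving the C2-symmetric bisphenol 6, whose two benzylic CH2 groups are homotopic.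
3. Aryl–acyl disconnection: phloroglucinol 7 and acid 8 give dihydrochalcone 9 (Friedel–Crafts acylation).
4. C1′–aryl disconnection: 9 and para-quinone methide 10 (from oxidation of either CH2 of 6, stored as methyl ether 11) give target 12; C1′ is set by 1,2-induction from C2′.
5. Rings: none is constructed; all four benzene rings are bought (two with 1, one each with 7 and 8).

The enantiomer of the TADDOLate template that delivers the (2R,3R)-diketone is assigned by a test reaction.

Abbreviation: TADDOLate = trans-2,2-dimethyl-α,α,α′,α′-tetraphenyl-1,3-dioxolane-4,5-dimethanolate (C31H28O4 dianion). TiCl2(TADDOLate) is C31H28Cl2O4Ti, made beforehand from TiCl2(OiPr)2 and the diol.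

**Step 1**
Reactants: 1 1-[4-(benzyloxy)phenyl]propan-1-one (two molecules)
Product: 4 (2R,3R)-1,4-bis[4-(benzyloxy)phenyl]-2,3-dimethylbutane-1,4-dione, via lithium (Z)-enolate 2 (not isolated), via titanium bis-enolate 3 (not isolated)
Conditions: LiN(iPr)2 (1.05 equiv), THF, −78 °C; TiCl2(TADDOLate) (0.5 equiv, its enantiomer chosen for the 2R,3R diketone), −78 to −40 °C; Cu(OSO2CF3)2 (1.05 equiv), EtCN, −78 °C; recrystallise
Reagents that add atoms: none
Why: Proposed new method: LiN(iPr)2 gives the (Z)-lithium enolate 2, two of which replace both chlorides of TiCl2(TADDOLate) to give the C2-symmetric bis-enolate 3 of tetravalent titanium; one-electron oxidation by divalent copper turns one bound enolate into an α-keto radical cation (an enolonium-type, electrophilic α-carbon) that is captured by the neighbouring, still nucleophilic enolate inside the chiral pocket, so like-face coupling of the two homotopic (Z)-enolates gives the dl (2R,3R) diketone and a second electron transfer releases it; the closest known reaction type is the dl-selective one-electron oxidative homocoupling of titanium and silicon bis-enolates of propiophenones, together with auxiliary-controlled oxidative dimerisation of chiral enolates (Saegusa-type enolate coupling).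

**Step 2**
Reactants: 4 (2R,3R)-1,4-bis[4-(benzyloxy)phenyl]-2,3-dimethylbutane-1,4-dione
Product: 6 4,4′-[(2S,3S)-2,3-dimethylbutane-1,4-diyl]diphenol, via tetraol 5 (not isolated)
Conditions: H2 (5 bar), Pd/C (10 wt% Pd), EtOH/AcOH 9:1, 40 °C
Reagents that add atoms: none
Why: Catalytic hydrogenolysis cleaves both O-benzyl ethers and reduces each aryl ketone to the benzylic alcohol (5), whose para-hydroxybenzylic C–O bond is then hydrogenolysed to CH2; the two methyl-bearing centres are not touched (the descriptor changes from R,R to S,S only because the carbonyl priority is lost), and weak acid at low temperature keeps enolisation and Paal–Knorr furan formation slower than C=O reduction.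

**Step 3**
Reactants: 7 phloroglucinol (benzene-1,3,5-triol); 8 3-(4-methoxyphenyl)propanoic acid
Product: 9 1-(2,4,6-trihydroxyphenyl)-3-(4-methoxyphenyl)propan-1-one
Conditions: BF3·OEt2 (neat, as solvent), 90 °C, 2 h; aq. NaOAc work-up
Reagents that add atoms: none
Why: Friedel–Crafts C-acylation of the very electron-rich triol by the BF3-activated acid; chelation of the product ketone as its BF2 complex suppresses a second acylation, and no stereocentre is formed.

**Step 4**
Reactants: 6 4,4′-[(2S,3S)-2,3-dimethylbutane-1,4-diyl]diphenol; 9 1-(2,4,6-trihydroxyphenyl)-3-(4-methoxyphenyl)propan-1-one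
Product: 12 1-{3-[(1S,2R,3S)-1,4-bis(4-hydroxyphenyl)-2,3-dimethylbutyl]-2,4,6-trihydroxyphenyl}-3-(4-methoxyphenyl)propan-1-one, via para-quinone methide 10 (not isolated), via benzylic methyl ether 11 (not isolated)
Conditions: 6 (2 equiv), DDQ (1 equiv), CH2Cl2/MeOH 4:1, 0 °C; filter, evaporate; then 9 (3 equiv), CF3CO2H (0.2 equiv), (CF3)2CHOH, −20 to 0 °C
Reagents that add atoms: none
Why: DDQ abstracts hydride from either of the two homotopic benzylic CH2 groups para to OH to give the same para-quinone methide 10, which methanol traps as ether 11 until the oxidant is gone; acid then re-forms 10, which undergoes Friedel–Crafts alkylation (1,6-conjugate addition) at one of the two equivalent free ring positions of 9, and C1′ (S) follows from 1,2-induction: in the conformer with C2′–H eclipsing the exocyclic C=C (allylic 1,3-strain) the arene attacks anti to the larger CH(CH3)CH2Ar branch.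

**Compound list**

1 | 1-[4-(benzyloxy)phenyl]propan-1-one | CCC(=O)c1ccc(OCc2ccccc2)cc1 | starting material
2 | lithium (Z)-1-[4-(benzyloxy)phenyl]prop-1-en-1-olate, LiOC(Ar)=CHCH3 | C/C=C(\O[Li])c1ccc(OCc2ccccc2)cc1 | intermediate
3 | (TADDOLato)bis{(Z)-1-[4-(benzyloxy)phenyl]prop-1-en-1-olato}titanium, Ti(TADDOLate)[OC(Ar)=CHCH3]2 (the structure does not show the hand of the TADDOLate) | C/C=C(\O[Ti]1(O/C(=C\C)c2ccc(OCc3ccccc3)cc2)OC(c2ccccc2)(c2ccccc2)C2OC(C)(C)OC2C(c2ccccc2)(c2ccccc2)O1)c1ccc(OCc2ccccc2)cc1 | intermediate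
4 | (2R,3R)-1,4-bis[4-(benzyloxy)phenyl]-2,3-dimethylbutane-1,4-dione | O=C(c1ccc(OCc2ccccc2)cc1)[C@H](C)[C@@H](C)C(=O)c1ccc(OCc2ccccc2)cc1 | intermediate
5 | (2R,3R)-1,4-bis(4-hydroxyphenyl)-2,3-dimethylbutane-1,4-diol (tetraol; carbinol centres C1 and C4 as a mixture) | OC(c1ccc(O)cc1)[C@H](C)[C@@H](C)C(O)c1ccc(O)cc1 | intermediate
6 | 4,4′-[(2S,3S)-2,3-dimethylbutane-1,4-diyl]diphenol | Oc1ccc(C[C@H](C)[C@@H](C)Cc2ccc(O)cc2)cc1 | intermediate
7 | phloroglucinol (benzene-1,3,5-triol) | Oc1cc(O)cc(O)c1 | starting material
8 | 3-(4-methoxyphenyl)propanoic acid | COc1ccc(CCC(=O)O)cc1 | starting material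
9 | 1-(2,4,6-trihydroxyphenyl)-3-(4-methoxyphenyl)propan-1-one | COc1ccc(CCC(=O)c2c(O)cc(O)cc2O)cc1 | intermediate
10 | 4-[(2R,3S)-4-(4-hydroxyphenyl)-2,3-dimethylbutylidene]cyclohexa-2,5-dien-1-one | O=C1C=CC(=C[C@H](C)[C@@H](C)Cc2ccc(O)cc2)C=C1 | intermediate
11 | 4-[(2R,3S)-4-(4-hydroxyphenyl)-1-methoxy-2,3-dimethylbutyl]phenol (both C1 epimers) | COC(c1ccc(O)cc1)[C@H](C)[C@@H](C)Cc1ccc(O)cc1 | intermediate
12 | 1-{3-[(1S,2R,3S)-1,4-bis(4-hydroxyphenyl)-2,3-dimethylbutyl]-2,4,6-trihydroxyphenyl}-3-(4-methoxyphenyl)propan-1-one | COc1ccc(CCC(=O)c2c(O)cc(O)c([C@H](c3ccc(O)cc3)[C@H](C)[C@@H](C)Cc3ccc(O)cc3)c2O)cc1 | target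

**Totals**

Total step count: 4. Longest linear sequence: 3 (steps 1, 2, 4); step 3 is a one-step side branch.

**Steps most likely to fail**

Step 1 (highest risk). The level and sense of induction of the titanium template, the dl/meso ratio and the redox window of the bis-enolate are all untested. Any minor enantiomer that survives recrystallisation would end up as the enantiomer of 12. The fallback moves stereocontrol from the metal template to a covalent auxiliary on the ketone while keeping the α–α oxidative coupling. It sets out from 1 and comes back at 4. Ketone 1 is condensed with (R)-1-amino-2-(methoxymethyl)pyrrolidine (chosen by analogy with the known sense of azaenolate alkylation) to the hydrazone (E)-1-[4-(benzyloxy)phenyl]-N-[(2R)-2-(methoxymethyl)pyrrolidin-1-yl]propan-1-imine F1. Deprotonation with LiN(iPr)2 in THF and oxidation of the azaenolate with CuCl2 at −78 °C gives the C2-symmetric bis-hydrazone (2R,3R)-1,4-bis[4-(benzyloxy)phenyl]-N1,N4-bis[(2R)-2-(methoxymethyl)pyrrolidin-1-yl]-2,3-dimethylbutane-1,4-diimine F2. Two-phase aqueous oxalic acid then cleaves both hydrazones without epimerisation to give 4, and the auxiliary is recovered.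

Step 4. The risks are: the statistical mono-oxidation of 6; oxidation of a phenol with no ortho substituents; a nucleophile (9) that is deactivated by its acyl group; a diastereomer ratio at C1′ that may be only about 3–5:1 (separation by HPLC); and loss of the C2′ configuration if the cation eliminates to the styrene. The fallback alkylates first and acylates last. It sets out from 6 (activated in the same way, through 11) and 7, and comes back at 12. The more nucleophilic, symmetric phloroglucinol 7 (5 equiv, CF3CO2H cat., (CF3)2CHOH, −20 °C) captures the quinone methide to give 2-[(1S,2R,3S)-1,4-bis(4-hydroxyphenyl)-2,3-dimethylbutyl]benzene-1,3,5-triol F3, which can be purified to a single diastereomer. Its two remaining ring positions are equivalent, so Friedel–Crafts acylation with acid 8 (BF3·OEt2, 60 °C) gives 12 directly.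

Step 2. The risks are acid-promoted epimerisation or furan formation of the 1,4-diketone before reduction, and incomplete deoxygenation. The fallback is a stepwise hydride route that removes the enolisable diketone under basic conditions first. It sets out from 4 and comes back at 6. NaBH4 (THF/MeOH, 0 °C) gives (2R,3R)-1,4-bis[4-(benzyloxy)phenyl]-2,3-dimethylbutane-1,4-diol F4. Ionic deoxygenation (Et3SiH, BF3·OEt2, CH2Cl2, −40 °C) gives 1,1′-[(2S,3S)-2,3-dimethylbutane-1,4-diyl]bis[4-(benzyloxy)benzene] F5. Neutral hydrogenolysis (H2, Pd/C, EtOAc, 25 °C) then removes the benzyl groups to give 6.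

**Further compounds**

F1 | step 1 | (E)-1-[4-(benzyloxy)phenyl]-N-[(2R)-2-(methoxymethyl)pyrrolidin-1-yl]propan-1-imine | CC/C(=N\N1CCC[C@@H]1COC)c1ccc(OCc2ccccc2)cc1
F2 | step 1 | (2R,3R)-1,4-bis[4-(benzyloxy)phenyl]-N1,N4-bis[(2R)-2-(methoxymethyl)pyrrolidin-1-yl]-2,3-dimethylbutane-1,4-diimine | COC[C@H]1CCCN1N=C(c1ccc(OCc2ccccc2)cc1)[C@H](C)[C@@H](C)C(=NN1CCC[C@@H]1COC)c1ccc(OCc2ccccc2)cc1
F3 | step 4 | 2-[(1S,2R,3S)-1,4-bis(4-hydroxyphenyl)-2,3-dimethylbutyl]benzene-1,3,5-triol | Oc1cc(O)c([C@H](c2ccc(O)cc2)[C@H](C)[C@@H](C)Cc2ccc(O)cc2)c(O)c1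
F4 | step 2 | (2R,3R)-1,4-bis[4-(benzyloxy)phenyl]-2,3-dimethylbutane-1,4-diol (carbinol centres as a mixture) | OC(c1ccc(OCc2ccccc2)cc1)[C@H](C)[C@@H](C)C(O)c1ccc(OCc2ccccc2)cc1
F5 | step 2 | 1,1′-[(2S,3S)-2,3-dimethylbutane-1,4-diyl]bis[4-(benzyloxy)benzene] | c1ccc(COc2ccc(C[C@H](C)[C@@H](C)Cc3ccc(OCc4ccccc4)cc3)cc2)cc1
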